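The constants used here were set for the occasion; no experiment stands behind them.

Per molar per minute is the unit of the two rate constants that pull on starting material: 5.0 /M/min for its step with partner to target, and 0.30 /M/min for its step with second substrate to cross product. Their ratio is therefore a plain number, and the contest is one of concentrations.

common to all: starting material 0.062 M

|  | partner | second substrate | time | remark |
|---|---|---|---|---|
| dusk | 0.0558 M | 0.310 M (fed, over 80.0 min) | 80 min | a stirred flask in which second substrate is dosed at a steady rate over 80.0 min without added volume, worked up at 80 min |
| winter | 0.0558 M | 0.310 M |  | one stirred flow tank at steady state, fed with the mixture as stated, mean residence time 80 min |
| spring | 0.0558 M (fed, over 80.0 min) | 0.310 M | 80 min | a stirred flask in which partner is dosed at a steady rate over 80.0 min without added volume, worked up at 80 min |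
| dawn | 0.0558 M | 0.310 M | 80 min | a closed flask charged with all of it at once and left for 80 min |

1. the set-up with the highest amount of target at the outlet or at the end, in percent of the starting material put in ("none" if the first two lie within 2 percentage points) (dusk / winter / spring / dawn / none)
2. amount of target at the outlet or at the end, in percent of the starting material put in, dusk
3. amount of target at the outlet or at the end, in percent of the starting material put in, winter
4. amount of target at the outlet or at the end, in percent of the starting material put in, spring
5. amount of target at the outlet or at the end, in percent of the starting material put in, dawn

- for target the idle adduct is counted in
- the stated concentrations are those of everything mixed, before any reaction; amounts are the same in each set-up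
- the feed brings no volume worth counting
- run time (dusk): 80 min

I divided the two rates. At the full charge of second substrate they ran level at 0.0186 M, and I called this the crossing concentration: the c(partner) at which starting material goes equally to target and cross product, which is c(second substrate) divided by k1/k2, the selectivity factor.

In dawn, c(partner) began at 0.0558 M, so my first estimate was a target share of 75.0%. But at that share c(partner) ended at 0.00930 M, less than the crossing, so the share could not hold. I therefore followed the fall: each partner spent cost starting material by the factor one plus crossing over c(partner). Down to the crossing this used 0.0576 M of the 0.062 M charged. I split the remaining 0.004366 M evenly, which gave 0.0394 M of target, or 63.5%.

Two objections remained. In dawn, step 3, in which second substrate takes partner, also eats partner, but at the full charge of second substrate the half-life of partner by that step is 53.2 min, longer than the 2.69 min starting life of starting material, so I expected it to pull my figure down only a little. Second substrate also sinks in dawn, and the part of that loss held with starting material, as cross product or adduct, is at most 20.0% of its charge, one per starting material. I expected this to pull the other way, so I kept the figure.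

In spring, the feed had brought as much partner as the crossing concentration after 26.7 min, counting none as consumed, later than the 7.5 min half-life that the step to cross product gives starting material at the charged second substrate. At one lifetime of starting material against that step the feed had brought 0.00750 M, a share of 28.7%, and I took that as a high guess, since it ignored the partner already used.

In dusk, the dosed second substrate put the crossing at 8.33 × 10⁻⁴ M after the first lifetime of starting material against partner, far under the charged c(partner). So I expected target just below the ceiling of 90.0% that the partner charge allows. I made no reckoning for winter.

The forecast gave 74% for dusk, 44% for winter, 24% for spring and 61% for dawn, and named dusk as best. Its ground was this: “Target formation needs starting material and partner together at high concentration while second substrate stays low”. My figures stood above its dawn and spring numbers, and my dusk figure above its dusk number.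

    starting material + partner → target (k1 = 5.0 /M/min)
    starting material + second substrate → cross product (k2 = 0.30 /M/min)
    second substrate + partner → second product (k3 = 0.042 /M/min)
    partner → decomposed reagent (k4 = 0.0021 /min)
    second substrate + target ⇌ idle adduct, settled at all times (K5 = 4.2 /M)

The simulation gave 84.3% for dusk, 44.2% for winter, 16.0% for spring and 63.1% for dawn, so dusk came first. Spring ended with 84.0% as cross product. Rescaled to the 80.8% of second substrate standing in spring at 40.0 min, the crossing was 0.0150 M, and c(partner) then was 0.0148 M, level with it, with starting material down to 1.05%.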